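**Target check.** The SMILES is 6,7-dimethoxycoumarin with a 7-coumarinyl-oxy group on C3. The molecule has no stereocenters, so it is achiral and the "single enantiomer" condition is trivially met.

**Retrosynthesis**
- Disconnect the C3 coumarin ring of the 6,7-dimethoxycoumarin half (lactone C2–O and C3–C4 bonds), as in a Perkin condensation. This gives 2-hydroxy-4,5-dimethoxybenzaldehyde (5) and the aryloxyacetic acid 4.
- Acid 4 comes from umbelliferone (1), which already carries the second coumarin ring, by O-alkylation with a bromoacetate and ester cleavage.
- The 7-coumarinyl–O–CH₂ unit supplies the C3 oxygen substituent. The 6,7-dimethoxycoumarin ring is the only ring formed, in the last step.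

**Route**

Step 1
Reactants: 1 (umbelliferone, 7-hydroxycoumarin); 2 (tert-butyl bromoacetate)
Product: 3 (tert-butyl 2-[(2-oxo-2H-chromen-7-yl)oxy]acetate)
Conditions: K2CO3, acetone, reflux, 6 h
Reagents that add atoms: tert-butyl bromoacetate, BrCC(=O)OC(C)(C)C
Why: Williamson ether synthesis at the acidic 7-phenol (pKa about 7.8) under mild base. The tert-butyl ester avoids hydroxide, which would open the coumarin lactone. No stereocenter is formed.

Step 2
Reactants: 3
Product: 4 ((2-oxo-2H-chromen-7-yl)oxyacetic acid)
Conditions: TFA, CH2Cl2, rt, 2 h
Reagents that add atoms: none
Why: Acid-mediated E1 cleavage of the tert-butyl ester gives isobutene and the free acid. The enol-lactone and the aryl ether are stable to TFA, and no stereocenter is involved.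

Step 3
Reactants: 4; 5 (2-hydroxy-4,5-dimethoxybenzaldehyde)
Product: 6 (daphnoretin methyl ether, 3-[(2-oxo-2H-chromen-7-yl)oxy]-6,7-dimethoxycoumarin)
Conditions: Ac2O, Et3N, 120–130 °C, 12 h
Reagents that add atoms: none (Ac2O only activates the acid and is lost as AcOH)
Why: Perkin-type condensation. The mixed anhydride of 4 forms an enolate that adds to the aldehyde. Lactonization onto the phenol and loss of water then give the aromatic 3-aryloxycoumarin. The product ring is planar and sp², so no stereocenter arises. The 4-OMe group of 5 becomes C7-OMe and the 5-OMe becomes C6-OMe, matching the target.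

**Final checks**
- Atom balance: 4 (C11H8O5) + 5 (C9H10O4) gives C20H14O7 (6) after loss of H2O and CO2 and the acetyl transfers. The target SMILES formula is C20H16O7 with two OMe groups: the coumarin carbons (9+9 = 18) plus two OMe (2) give 20 C. Hydrogens: 6 has H3 and H4 of the right-hand ring (2), H5, H6 and H8 of the right-hand ring (3), H4 of the left-hand ring (1), H5 and H8 of the left-hand ring (2), and 6 H from the two OMe groups, for 14 H. So the formula is C20H14O7, and the pattern matches the SMILES.
- Functional groups: the lactones survive Steps 1 and 2 (no aqueous base, no hydrogenation), and the methyl ethers survive TFA and Ac2O.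
- Stereochemistry: the target is achiral and nothing is set or scrambled.
- Assumption: 2-hydroxy-4,5-dimethoxybenzaldehyde is commercially available, as are umbelliferone and tert-butyl bromoacetate.

**Compound list**

| No. | Name | SMILES | Role |
|---|---|---|---|
| 1 | Umbelliferone (7-hydroxycoumarin) | O=c1ccc2ccc(O)cc2o1 | starting material |
| 2 | tert-Butyl bromoacetate | BrCC(=O)OC(C)(C)C | starting material |
| 3 | tert-Butyl (2-oxochromen-7-yl)oxyacetate | CC(C)(C)OC(=O)COc1ccc2ccc(=O)oc2c1 | intermediate |
| 4 | (2-Oxochromen-7-yl)oxyacetic acid | OC(=O)COc1ccc2ccc(=O)oc2c1 | intermediate |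
| 5 | 2-Hydroxy-4,5-dimethoxybenzaldehyde | COc1cc(C=O)c(O)cc1OC | starting material |
| 6 | Daphnoretin methyl ether | COc1cc2cc(Oc3ccc4ccc(=O)oc4c3)c(=O)oc2cc1OC | target |

**Total steps:** 3. **Longest linear sequence:** 3 steps (1 → 3 → 4 → 6).

**Three steps most likely to fail**
1. **Step 3 (Perkin condensation).** Yields can be modest because of competing acetylation and decarboxylative side reactions at high temperature. Fallback: change the bond-forming strategy. Make 3-bromo-6,7-dimethoxycoumarin from 5 by Perkin condensation with bromoacetic acid or by bromination of 6,7-dimethoxycoumarin. Then couple it with umbelliferone by Cu-catalyzed Ullmann C–O coupling (CuI, N,N-dimethylglycine, Cs2CO3, dioxane, 100 °C).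
2. **Step 2 (ester cleavage).** Strong acid could in principle disturb the coumarin. Fallback: use ethyl bromoacetate in Step 1 and cleave the ethyl ester under neutral conditions with Me3SnOH in DCE at 60 °C. This avoids both strong acid and aqueous hydroxide.
3. **Step 1 (O-alkylation).** Alkylation could be incomplete or give C-alkylation. Fallback: a Mitsunobu etherification of umbelliferone with tert-butyl glycolate (PPh3, DIAD, THF), which forms the same aryl ether under neutral conditions.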